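**Plan**

Numbering (drimane): ring A = C1–C2–C3(OH)–C4(Me2)–C5–C10(Me); ring B = C5–C6–C7=C8(Me)–C9(C11H2OAr)–C10.
Retrosynthetic cuts, in order: the O–C11 aryl ether; then (after C3 alcohol → ketone and C1–C2 → enone) the two C4–CH3 bonds and the C1=C2 bond of ring A (aldol); last C5–C6 and C9–C10 of ring B together.
Forward: ring B is made first, in one enantioselective Diels–Alder step, from an acyclic diene (C6–C9 and C11) and an acyclic (E)-2-methyl-2-enal (C1, C10, C5, C4–C2). Ring A then closes by aldol condensation of the C2 methyl ketone onto the C1 aldehyde; C4 is dimethylated, C1=C2 and C3=O are reduced, and scopoletin is attached last.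
Enabling feature: ring B is a cyclohexene whose C7=C8 bond lies opposite the C5–C10 fusion bond, and C10 is quaternary and carries C1, so C1 held at the aldehyde level activates C5=C10. H-5/CH3-10 trans maps onto an E dienophile, and C11/CH3-10 trans onto the endo mode.
Stereochemistry: C5, C9 and C10 come from the catalyst-controlled cycloaddition; C3 comes from equatorial hydride delivery to the 4,4-dimethyl-3-ketone. Helpers: the formyl group (becomes C1), a dioxolane on C3, a silyl ether on O11.

Key step: step 5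

Assumption: the face rule of the formyl C–H···O binding model is taken to hold for the 2-methyl-2-enal dienophile (the (S)-catalyst exposing the Cα-re face), so the (R)-catalyst is specified; if the adduct proves antipodal, the (S)-catalyst is used and nothing else changes.

**Route**

Step 1
Reactants: 1 (2E)-3-methylpent-2-en-4-yn-1-ol
Product: 2 tert-butyl{[(2E)-3-methylpent-2-en-4-yn-1-yl]oxy}diphenylsilane
Conditions: TBDPSCl, imidazole, CH2Cl2, 0 °C to rt
Reagents that add atoms: tert-butyl(chloro)diphenylsilane (TBDPSCl), CC(C)(C)[Si](Cl)(c1ccccc1)c1ccccc1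
Why: Silylation of a primary allylic alcohol is routine and gives an ether that should survive the later Lewis acid, aqueous acid, alkoxide and hydride steps.

Step 2
Reactants: 2 tert-butyl{[(2E)-3-methylpent-2-en-4-yn-1-yl]oxy}diphenylsilane
Product: 3 tert-butyl{[(2E)-3-methylpenta-2,4-dien-1-yl]oxy}diphenylsilane
Conditions: H2 (1 atm), Pd/CaCO3 poisoned with Pb(OAc)2, quinoline, hexane/EtOAc, rt, stopped after one equivalent of H2
Reagents that add atoms: none
Why: Partial hydrogenation of a terminal alkyne on poisoned palladium should stop at the vinyl group and leave the E-trisubstituted double bond untouched, giving the diene with its CH2O group on the outside of the C9 terminus.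

Step 3
Reactants: 4 ethyl (2-methyl-1,3-dioxolan-2-yl)acetate
Product: 5 (2-methyl-1,3-dioxolan-2-yl)acetaldehyde
Conditions: i-Bu2AlH (1.05 equiv), CH2Cl2, −78 °C; aq. potassium sodium tartrate
Reagents that add atoms: none
Why: Partial reduction of an ester with i-Bu2AlH at −78 °C stops at the aluminium hemiacetal, which releases the aldehyde on work-up, and the ketal is inert to hydride.

Step 4
Reactants: 5 (2-methyl-1,3-dioxolan-2-yl)acetaldehyde; 6 2-(triphenyl-λ5-phosphanylidene)propanal
Product: 7 (2E)-2-methyl-4-(2-methyl-1,3-dioxolan-2-yl)but-2-enal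
Conditions: toluene, 80 °C
Reagents that add atoms: none
Why: Wittig olefination with a stabilized formyl ylide should give the E-2-methyl-2-enal, the geometry that later places H-5 trans to the C10 methyl group.

Step 5
Reactants: 3 tert-butyl{[(2E)-3-methylpenta-2,4-dien-1-yl]oxy}diphenylsilane; 7 (2E)-2-methyl-4-(2-methyl-1,3-dioxolan-2-yl)but-2-enal
Product: 8 (1R,2S,6R)-2-({[tert-butyl(diphenyl)silyl]oxy}methyl)-1,3-dimethyl-6-[(2-methyl-1,3-dioxolan-2-yl)methyl]cyclohex-3-ene-1-carbaldehyde
Conditions: [C24H25BNO]+ [N(SO2CF3)2]− (N-protonated (R)-B-(2-methylphenyl)oxazaborolidine from (R)-α,α-diphenylprolinol, made in situ from the oxazaborolidine C24H24BNO and HN(SO2CF3)2; 20 mol %), 3 (1.5 equiv), CH2Cl2, −40 to −20 °C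
Reagents that add atoms: none
Why: The protonated oxazaborolidine binds the formyl oxygen of 7 (formyl C–H held by the ring oxygen), lowers the LUMO of the s-trans enal and lets diene 3 add in a concerted but asynchronous [4+2] cycloaddition in which C5–C6 forms ahead of C9–C10. The closest known reaction type is the chiral-oxazaborolidinium-catalysed Diels–Alder reaction of 2-methyl-2-enals (tiglaldehyde-type dienophiles) with acyclic 1,3-dienes. Ring B closes by an intermolecular suprafacial–suprafacial six-electron cycloaddition that leaves the C7=C8 double bond and its methyl group in place. C5 and C10 (H-5 trans to the C10 methyl) follow stereospecifically from the E geometry of 7; C9 (CH2OSi trans to the C10 methyl, cis to the formyl group) follows from the endo position of the catalyst-bound formyl group relative to the E-configured diene terminus; the absolute sense follows from the aryl group of the catalyst, which covers one face of the enal so that the diene meets the Cα-si face. The step needs ortho regioselectivity (C9 bonded to C10), endo selectivity and face selectivity: the first should be secured because the unsubstituted, less hindered terminus C6 of a 1-alkyl-substituted diene is the more nucleophilic one and meets the β-carbon C5, the second by the usual endo preference of a Lewis-acid-bound formyl group with acyclic dienes, and the third by the catalyst.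

Step 6
Reactants: 8 (1R,2S,6R)-2-({[tert-butyl(diphenyl)silyl]oxy}methyl)-1,3-dimethyl-6-[(2-methyl-1,3-dioxolan-2-yl)methyl]cyclohex-3-ene-1-carbaldehyde
Product: 10 (4aS,5S,8aR)-5-({[tert-butyl(diphenyl)silyl]oxy}methyl)-4a,6-dimethyl-4a,5,8,8a-tetrahydronaphthalen-2(1H)-one, via keto aldehyde 9 (not isolated)
Conditions: 1 M HCl (cat.), THF/H2O, rt; then NaOMe (0.3 equiv), MeOH, 50 °C
Reagents that add atoms: water, O
Why: Ketal hydrolysis frees the methyl ketone, whose methyl group (C2) should close ring A onto the non-enolizable C1 aldehyde by intramolecular aldol condensation (the six-membered ring is the only unstrained closure), with no acidic hydrogen at C5, C9 or C10.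

Step 7
Reactants: 10 (4aS,5S,8aR)-5-({[tert-butyl(diphenyl)silyl]oxy}methyl)-4a,6-dimethyl-4a,5,8,8a-tetrahydronaphthalen-2(1H)-one
Product: 11 (4aR,5S,8aS)-5-({[tert-butyl(diphenyl)silyl]oxy}methyl)-1,1,4a,6-tetramethyl-4a,5,8,8a-tetrahydronaphthalen-2(1H)-one
Conditions: KOt-Bu (3 equiv), MeI (6 equiv), t-BuOH/THF, 0 °C to rt
Reagents that add atoms: iodomethane (MeI), CI
Why: The enone can enolize only toward C4 (C2 is vinylic, C10 is quaternary), so exhaustive alkylation of the cross-conjugated enolate should place both methyl groups on C4.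

Step 8
Reactants: 11 (4aR,5S,8aS)-5-({[tert-butyl(diphenyl)silyl]oxy}methyl)-1,1,4a,6-tetramethyl-4a,5,8,8a-tetrahydronaphthalen-2(1H)-one
Product: 12 (4aR,5S,8aS)-5-({[tert-butyl(diphenyl)silyl]oxy}methyl)-1,1,4a,6-tetramethyl-3,4,4a,5,8,8a-hexahydronaphthalen-2(1H)-one
Conditions: H2 (1 atm), RhCl(PPh3)3 (5 mol %), benzene/EtOH, rt
Reagents that add atoms: none
Why: Homogeneous hydrogenation with RhCl(PPh3)3 should saturate the cis-disubstituted C1=C2 enone bond and leave the trisubstituted C7=C8 bond unreduced and unmigrated.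

Step 9
Reactants: 12 (4aR,5S,8aS)-5-({[tert-butyl(diphenyl)silyl]oxy}methyl)-1,1,4a,6-tetramethyl-3,4,4a,5,8,8a-hexahydronaphthalen-2(1H)-one
Product: 13 (2S,4aR,5S,8aS)-5-({[tert-butyl(diphenyl)silyl]oxy}methyl)-1,1,4a,6-tetramethyl-1,2,3,4,4a,5,8,8a-octahydronaphthalen-2-ol
Conditions: LiBH(s-Bu)3 (1.5 equiv), THF, −78 to 0 °C; then H2O
Reagents that add atoms: none
Why: A bulky trialkylborohydride should attack the chair 4,4-dimethyl-3-ketone along the equatorial direction and so give the axial C3 alcohol, cis to H-5 and trans to the C10 methyl group, as in the target.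

Step 10
Reactants: 13 (2S,4aR,5S,8aS)-5-({[tert-butyl(diphenyl)silyl]oxy}methyl)-1,1,4a,6-tetramethyl-1,2,3,4,4a,5,8,8a-octahydronaphthalen-2-ol
Product: 14 (2S,4aR,5S,8aS)-5-(hydroxymethyl)-1,1,4a,6-tetramethyl-1,2,3,4,4a,5,8,8a-octahydronaphthalen-2-ol
Conditions: n-Bu4NF (1.5 equiv), THF, rt
Reagents that add atoms: none
Why: Fluoride-induced desilylation frees the primary C11 alcohol without touching any stereocentre or the alkene.

Step 11
Reactants: 14 (2S,4aR,5S,8aS)-5-(hydroxymethyl)-1,1,4a,6-tetramethyl-1,2,3,4,4a,5,8,8a-octahydronaphthalen-2-ol; 15 scopoletin (7-hydroxy-6-methoxy-2H-chromen-2-one)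
Product: 16 7-{[(1S,4aS,6S,8aR)-6-hydroxy-2,5,5,8a-tetramethyl-1,4,4a,5,6,7,8,8a-octahydronaphthalen-1-yl]methoxy}-6-methoxy-2H-chromen-2-one (CNP0218138.1)
Conditions: PPh3 (1.5 equiv), diisopropyl azodicarboxylate (1.5 equiv), 15 (1.2 equiv), THF, 0 °C to rt
Reagents that add atoms: none
Why: Mitsunobu etherification should engage only the primary C11 alcohol with the acidic 7-hydroxyl of the coumarin, the axial C3 alcohol beside the quaternary C4 being too hindered to form the oxyphosphonium salt, and no stereocentre is involved.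

**Compound list**

1 | (2E)-3-methylpent-2-en-4-yn-1-ol | C#C/C(C)=C/CO | starting material
2 | tert-butyl{[(2E)-3-methylpent-2-en-4-yn-1-yl]oxy}diphenylsilane | C#C/C(C)=C/CO[Si](c1ccccc1)(c1ccccc1)C(C)(C)C | intermediate
3 | tert-butyl{[(2E)-3-methylpenta-2,4-dien-1-yl]oxy}diphenylsilane | C=C/C(C)=C/CO[Si](c1ccccc1)(c1ccccc1)C(C)(C)C | intermediate
4 | ethyl (2-methyl-1,3-dioxolan-2-yl)acetate | CCOC(=O)CC1(C)OCCO1 | starting material
5 | (2-methyl-1,3-dioxolan-2-yl)acetaldehyde | O=CCC1(C)OCCO1 | intermediate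
6 | 2-(triphenyl-λ5-phosphanylidene)propanal | CC(C=O)=P(c1ccccc1)(c1ccccc1)c1ccccc1 | starting material
7 | (2E)-2-methyl-4-(2-methyl-1,3-dioxolan-2-yl)but-2-enal | O=C/C(C)=C/CC1(C)OCCO1 | intermediate
8 | (1R,2S,6R)-2-({[tert-butyl(diphenyl)silyl]oxy}methyl)-1,3-dimethyl-6-[(2-methyl-1,3-dioxolan-2-yl)methyl]cyclohex-3-ene-1-carbaldehyde | CC(C)(C)[Si](OC[C@H]1C(C)=CC[C@H](CC2(C)OCCO2)[C@]1(C=O)C)(c1ccccc1)c1ccccc1 | intermediate
9 | (1R,2S,6R)-2-({[tert-butyl(diphenyl)silyl]oxy}methyl)-1,3-dimethyl-6-(2-oxopropyl)cyclohex-3-ene-1-carbaldehyde (keto aldehyde, not isolated) | CC(C)(C)[Si](OC[C@H]1C(C)=CC[C@H](CC(C)=O)[C@]1(C=O)C)(c1ccccc1)c1ccccc1 | intermediate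
10 | (4aS,5S,8aR)-5-({[tert-butyl(diphenyl)silyl]oxy}methyl)-4a,6-dimethyl-4a,5,8,8a-tetrahydronaphthalen-2(1H)-one | CC(C)(C)[Si](OC[C@H]1C(C)=CC[C@@H]2CC(=O)C=C[C@]21C)(c1ccccc1)c1ccccc1 | intermediate
11 | (4aR,5S,8aS)-5-({[tert-butyl(diphenyl)silyl]oxy}methyl)-1,1,4a,6-tetramethyl-4a,5,8,8a-tetrahydronaphthalen-2(1H)-one | CC(C)(C)[Si](OC[C@H]1C(C)=CC[C@@H]2C(C)(C)C(=O)C=C[C@]21C)(c1ccccc1)c1ccccc1 | intermediate
12 | (4aR,5S,8aS)-5-({[tert-butyl(diphenyl)silyl]oxy}methyl)-1,1,4a,6-tetramethyl-3,4,4a,5,8,8a-hexahydronaphthalen-2(1H)-one | CC(C)(C)[Si](OC[C@H]1C(C)=CC[C@@H]2C(C)(C)C(=O)CC[C@]21C)(c1ccccc1)c1ccccc1 | intermediate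
13 | (2S,4aR,5S,8aS)-5-({[tert-butyl(diphenyl)silyl]oxy}methyl)-1,1,4a,6-tetramethyl-1,2,3,4,4a,5,8,8a-octahydronaphthalen-2-ol | CC(C)(C)[Si](OC[C@H]1C(C)=CC[C@@H]2C(C)(C)[C@@H](O)CC[C@]21C)(c1ccccc1)c1ccccc1 | intermediate
14 | (2S,4aR,5S,8aS)-5-(hydroxymethyl)-1,1,4a,6-tetramethyl-1,2,3,4,4a,5,8,8a-octahydronaphthalen-2-ol | OC[C@H]1C(C)=CC[C@@H]2C(C)(C)[C@@H](O)CC[C@]21C | intermediate
15 | scopoletin (7-hydroxy-6-methoxy-2H-chromen-2-one) | COc1cc2ccc(=O)oc2cc1O | starting material
16 | 7-{[(1S,4aS,6S,8aR)-6-hydroxy-2,5,5,8a-tetramethyl-1,4,4a,5,6,7,8,8a-octahydronaphthalen-1-yl]methoxy}-6-methoxy-2H-chromen-2-one | COc1cc2ccc(=O)oc2cc1OC[C@H]1C(C)=CC[C@@H]2C(C)(C)[C@@H](O)CC[C@]21C | target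

**Count and risks**

Total step count: 11. Longest linear sequence: 9 steps (1, 2, 5, 6, 7, 8, 9, 10, 11).

Steps most likely to fail:

Step 5. The trisubstituted enal may add too slowly. Selectivity may leak to the exo mode (C9 epimer) or to the other regiochemistry, the face selectivity may erode, and the acidic catalyst may open the dioxolane. Fallback, setting out from diene 3 and returning at enone 10: the enal is replaced by commercial 2-methoxy-5-methyl-1,4-benzoquinone (COC1=CC(=O)C(C)=CC1=O), a far more reactive dienophile. With the same chiral oxazaborolidinium triflimide, the boron should sit on the vinylogous-ester carbonyl and direct C9 of the diene to the methyl-bearing carbon, giving the cis-fused endo adduct F1. C5, now α to the C4 ketone, is epimerized with aqueous NaOH in dioxane to the trans-fused enedione F2. LiAlH4 in THF reduces both carbonyl groups to the diol F3. Aqueous HCl in THF hydrolyses the enol ether and eliminates the C1 hydroxyl, giving the hydroxy enone F4. Ac2O in pyridine gives the acetate F5, and zinc in acetic acid removes the α-acetoxy group to give 10.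

Step 11. Displacement at the β-branched, axially placed primary oxyphosphonium centre may be sluggish, and elimination toward an exocyclic diene may compete. Fallback, setting out from diol 14 and returning at 16: the primary alcohol is sulfonylated selectively (MsCl, Et3N, CH2Cl2, −20 °C) to the primary methanesulfonate F6, which is then displaced by the caesium phenoxide of scopoletin 15 (Cs2CO3, DMF, 60 °C) in a Williamson etherification.

Step 8. Turnover may be slow at a double bond flanked by the quaternary C10, and forcing the hydrogenation may reduce or migrate the C7=C8 bond. Fallback, setting out from enone 11 and returning at ketone 12: hydrogen addition is replaced by conjugate hydride delivery from [(Ph3P)CuH]6 (catalytic, with PhMe2SiH as hydride source, toluene, rt), which acts only on the enone and gives 12 after hydrolysis of the silyl enol ether. No new compound is formed.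

**Further compounds**

F1 | step 5 | cis-fused endo adduct, 5-({[tert-butyl(diphenyl)silyl]oxy}methyl)-2-methoxy-4a,6-dimethyl-4a,5,8,8a-tetrahydronaphthalene-1,4-dione, H-8a cis and the C5 side chain trans to the 4a-methyl group | CC(C)(C)[Si](OC[C@H]1C(C)=CC[C@H]2C(=O)C(OC)=CC(=O)[C@]21C)(c1ccccc1)c1ccccc1
F2 | step 5 | trans-fused C8a epimer of F1 (H-8a trans to the 4a-methyl group) | CC(C)(C)[Si](OC[C@H]1C(C)=CC[C@@H]2C(=O)C(OC)=CC(=O)[C@]21C)(c1ccccc1)c1ccccc1
F3 | step 5 | trans-fused diol, 5-({[tert-butyl(diphenyl)silyl]oxy}methyl)-2-methoxy-4a,6-dimethyl-1,4,4a,5,8,8a-hexahydronaphthalene-1,4-diol (carbinol centres unassigned) | CC(C)(C)[Si](OC[C@H]1C(C)=CC[C@@H]2C(O)C(OC)=CC(O)[C@]21C)(c1ccccc1)c1ccccc1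
F4 | step 5 | trans-fused hydroxy enone, 5-({[tert-butyl(diphenyl)silyl]oxy}methyl)-1-hydroxy-4a,6-dimethyl-4a,5,8,8a-tetrahydronaphthalen-2(1H)-one (carbinol centre unassigned) | CC(C)(C)[Si](OC[C@H]1C(C)=CC[C@@H]2C(O)C(=O)C=C[C@]21C)(c1ccccc1)c1ccccc1
F5 | step 5 | acetate of F4, 5-({[tert-butyl(diphenyl)silyl]oxy}methyl)-4a,6-dimethyl-2-oxo-1,2,4a,5,8,8a-hexahydronaphthalen-1-yl acetate | CC(C)(C)[Si](OC[C@H]1C(C)=CC[C@@H]2C(OC(C)=O)C(=O)C=C[C@]21C)(c1ccccc1)c1ccccc1
F6 | step 11 | [(1S,4aS,6S,8aR)-6-hydroxy-2,5,5,8a-tetramethyl-1,4,4a,5,6,7,8,8a-octahydronaphthalen-1-yl]methyl methanesulfonate | CS(=O)(=O)OC[C@H]1C(C)=CC[C@@H]2C(C)(C)[C@@H](O)CC[C@]21C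
F0 | step 8 | none | none
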